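(The earlier runs and the new flask are simulated on assumed constants.)

- The vessel is closed, stirred and isothermal, and it holds substrate and other conformer together; I reckon everything as a fraction of that joint charge.

| setting | Wednesday's | Tuesday's | flask |
|---|---|---|---|
| substrate | 0.10 M | 0.10 M | 0.10 M |
| other conformer | 0.050 M | 0.075 M | 0.100 M |
| remark | run made earlier | run made earlier |  |
| time |  |  | 2.5 h |

| run | time / min | substrate / % | target / % | isomer of the product / % |
|---|---|---|---|---|
| Wednesday's | 8.00 | 3 | 10 | 42 |
| Wednesday's | 15.0 | 2 | 6 | 51 |
| Wednesday's | 25.0 | 0 | 3 | 53 |
| Wednesday's | 50.0 | 0 | 1 | 51 |
| Wednesday's | 90.0 | 0 | 3 | 52 |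
| Tuesday's | 20.0 | 1 | 5 | 55 |
| Tuesday's | 40.0 | 1 | 2 | 61 |
| Tuesday's | 50.0 | 0 | 6 | 60 |
| Tuesday's | 80.0 | 2 | 4 | 60 |
| Tuesday's | 90.0 | 0 | 2 | 62 |

(each reading ± 1.5 percentage points)

- the earlier runs were read with a standard deviation of 1.5 percentage points
- in a conversion other conformer counts as not yet reacted
- the reaction counts as stopped when no species that holds the substrate and other conformer together changes by six tenths of a point or more over the second half of the time

- why nothing more happens at 2.5 h, or that something still does (other conformer counts as not reacted) (it is still moving / forward and back rates have come level / all of the substrate has reacted)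
- part of the substrate and other conformer together gone at 2.5 h
- the target standing at 2.5 h, as a percentage of the substrate and other conformer together charged
- the isomer of the product standing at 2.5 h, as a percentage of the substrate and other conformer together charged

- My first estimate comes from what the readings do not add up to. Averaged over the last 3 readings, Wednesday's run leaves 45.7 % unread and Tuesday's run leaves 34.7 %: this is the mass-balance gap.
- My objection is that this gap might be other conformer still standing, which would make conversion low. But in Wednesday's run it exceeds the 33.3 % of conformer charged, while substrate reads 0 % at the last reading.
- So I try a better quantity, the toll: the unread amount as a share of the substrate charge. It is 68.5 % on Wednesday and 60.7 % on Tuesday, so in these readings it did not rise with more conformer. I take the mean, 64.6 %, and count the conformer as ending in read products.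
- Those two values differ, and in this flask that moves the gap by 2 percentage points either way, against a scatter of 1.5 points on one reading.
- In this flask the toll gives a gap of 32.3 %, which leaves 67.7 % read. Target is the small correction: over the last 3 readings of both runs it reads 5.62 % of the isomer. That makes target 3.60 % and isomer 64.1 %. I expect the flask to have stopped with its substrate reacted away, at conversion near 100 %.
- The forecast, “That points to balanced rates”, says that forward and back rates have come level, with conversion 71 %, target 4.5 % and isomer 67 %; I differ from it on the stop and the conversion.
- In the flask all of the substrate has reacted: conversion 100 %, target 2.87 %, isomer 63.1 %. At 1.25 h substrate already stands at 0 % and other conformer at 0 %. The unread part is side product, 34.0 % with each counted as two, so the toll in this flask comes to 68.0 %.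

    substrate + target → side product (k = 6.80 M⁻¹ min⁻¹)
    target ⇌ isomer of the product (K = 22.0, k = 0.140 min⁻¹)
    substrate ⇌ other conformer (K = 0.840, k = 0.00590 min⁻¹)
    substrate → target (k = 0.170 min⁻¹)
    other conformer → isomer of the product (k = 0.390 min⁻¹)

- In the neighbour flask with 0.025 M of other conformer, my toll gives a gap of 51.7 % and isomer 45.7 %. The computed flask holds 52.2 % side product and 45.8 % isomer.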